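The runs are calculated on assumed constants, and the scatter is random.

The vessel is closed, stirred and held at one temperature; what it holds at 4.0 h, and what an intervention can still reach, is the question.

| flask | Z | E | J | D | temperature | remark | time |
|---|---|---|---|---|---|---|---|
| grey | 0.10 M | 0.10 M | 0.30 M | 15 mM | 40 °C | the very flask that is asked about, followed so far |  |
| amber | 0.10 M | 0.10 M | 0.30 M | 30 mM | 40 °C | run made earlier |  |
| flask | 0.10 M | 0.10 M | 0.300 M | 15 mM | 40 °C |  | 4.0 h |

- grey (time / min: X / %): 15.0: 37.6; 30.0: 38.0; 50.0: 38.5; 90.0: 38.4; 180: 38.3
- amber (time / min: X / %): 4.00: 38.5; 8.00: 42.9; 12.0: 44.4; 15.0: 44.7; 20.0: 45.1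

(each reading ± 0.3 percentage points)

- autumn: at 4.0 h raise the temperature by 10 K, then wait 80 min
- spring: at 4.0 h add D, 50.0% of the amount charged, then wait 80 min
- summer: at 4.0 h take out 90% of the X then present, then wait 80 min
- noon: at 4.0 h add J, 100% of the amount charged, then wait 80 min
- dusk: change nothing and wait 80 min more

- D is single-handed; Z and E are mirror images of each other, charged as a racemate, each of them at the stated concentration
- removed X is counted in
- the earlier runs do not show what temperature does; that part of a forecast is a guess
- additions bring no volume worth counting

* X, in percent of the Z and E together first charged, at 4.0 h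
* the option that brings most further X ("none" if no option brings more than 2 percentage points) (autumn / spring / summer / noon / dusk / none)
* X present, with what was taken out counted in, in percent of the Z and E together first charged, after autumn
* X present, with what was taken out counted in, in percent of the Z and E together first charged, after spring

Begin with the main step: J and Z meet on D and give X, and D comes out again. By itself this step runs until Z is used up, so X ends at 50.0% of the racemate. Add a slower path for E and that number stands, because the J charged exceeds what Z and E together ask. Yet the grey flask lies flat at 38.4% and the amber flask at 45.1%, so a further process, with a time constant of minutes, ends the work.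

Z falls in proportion to itself, J and D. Dividing that rate by the rate of the further process takes time out, and what remains is a total. The grey flask leaves 23.2% of its Z, and the amber flask 9.80%. So, as readings:

grey: ln(Z charged / Z left) / D = 0.0974 mM⁻¹

amber: the same = 0.0774 mM⁻¹

The first line defines the reach, the logarithm of Z charged over Z left per unit of D. Twice the D brought a smaller reach. My reading: D returns from each turn, whereas J is eaten by the making, so a J that also dies by itself leaves less to die the more product forms. Then the grey flask stands at about its plateau at 4.0 h. In this reckoning autumn, spring, summer and dusk add nothing, and noon, fresh J on the Z that is left, is taken at the grey reach as a first estimate: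

X after noon, estimated = 47.3%, a gain of 8.9 percentage points

The second dose meets less Z than the first, so by my reading its reach is larger and this estimate lies low.

The forecast gives 38.4% now, 38.5% after autumn and 45% after spring, and names spring as best, holding that “Fresh D should work”, which parts from my reckoning.

The flask gives 38.4% at 4.0 h, 38.4% after autumn and 38.4% after spring. The best option is noon, with a gain of 10 points.

    J + D + Z → D + X (k = 73.8 L² mol⁻² min⁻¹, Ea = 36.0 kJ mol⁻¹)
    J + D + E → D + L (k = 26.9 L² mol⁻² min⁻¹, Ea = 46.0 kJ mol⁻¹)
    J → G (k = 0.138 min⁻¹, Ea = 91.0 kJ mol⁻¹)
    (constants at 40 °C)

J, the limiting reagent here, stands at 0% at 4.0 h, while D stands at 100%. Part of the shortfall is the loss of J to G: the run without that loss reaches 50.0% instead of 38.4%. The gain by noon hangs on the same loss: 10 points with it, 0 points without it. The reach is therefore the ratio of the constant of the Z step to that of the loss, times the G formed: 0.0973 mM⁻¹, beside the 0.0974 mM⁻¹ read from the grey plateau.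

The neighbour with 0.060 M of D forms 0.125 M of G, so its reach is 0.0668 mM⁻¹, which leaves 1.81% of its Z and gives X at 49.1%. The computed flask holds 1.8% of its Z and 49.1% of X.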